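**Plan**

- Retrosynthesis: the C4 carbinol and the C5–C6 single bond of the oxane are traced back to the ketone and enol-ether double bond of a 2,3-dihydro-4H-pyran-4-one (10). Its aryl–ring bond is then cut, which restores a flat 4H-pyran-4-one (8) and an arylboronic acid (9). The pyranone is cut into an acid chloride (4) and 4-methoxybut-3-en-2-one (5).
- Forward: the six-membered oxygen ring is first built aromatic (Claisen acylation, cyclodehydration). It is then dearomatized by enantioselective aryl addition at its only unsubstituted oxygen-bearing carbon, and finally saturated.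
- Enabling feature: the 4H-pyran-4-one ring (O1, C2–C6) is a cross-conjugated bis(enol ether) ketone. Its C4 carbonyl activates the C5=C6 bond for aryl–palladium insertion at C6–H and later becomes the ring hydroxyl, so no helper group has to be taken out.
- Stereochemistry: C7 comes from O-benzyl-D-tyrosine (diazotization with retention); the aryl-bearing carbon from the chiral palladium catalyst; the side-chain-bearing ring carbon from hydrogenation anti to the aryl group; the ring carbinol from axial hydride delivery. The target ring is all-cis, all-equatorial.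
- Protecting groups: three benzyl ethers, all removed in the hydrogenation step.

Key step: step 6

Remark: ring positions are numbered as in the name of each compound (C6 of pyranone 8 becomes C2 of 10, 11 and 12), and the exocyclic carbinol carbon is called C7 throughout. Compounds 1, 5 and 9 are taken as commercial. The (S)-ligand is assumed to deliver the aryl group to the face that gives 2R; if the sense of induction is opposite, its enantiomer is used with no other change.

**Step 1**
Reactants: 1 O-benzyl-D-tyrosine
Product: 2 (2R)-3-[4-(benzyloxy)phenyl]-2-hydroxypropanoic acid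
Conditions: NaNO2, 1 M H2SO4, 1,4-dioxane/H2O, 0 °C to rt
Reagents that add atoms: water (O)
Why: Diazotization of an α-amino acid in aqueous acid should give the α-hydroxy acid with net retention (double inversion through the α-lactone formed by carboxylate participation), which fixes C7 as R; the aryl benzyl ether tolerates dilute acid.

**Step 2**
Reactants: 2 (2R)-3-[4-(benzyloxy)phenyl]-2-hydroxypropanoic acid
Product: 3 (2R)-2-(benzyloxy)-3-[4-(benzyloxy)phenyl]propanoic acid
Conditions: NaH (2.3 equiv), BnBr (1.1 equiv), Bu4NI (cat.), THF, 0 °C to rt; then 1 M HCl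
Reagents that add atoms: benzyl bromide (BrCc1ccccc1)
Why: Williamson etherification of the alkoxide–carboxylate dianion should occur at the far more nucleophilic alkoxide, and the carboxylate protects the α-hydrogen from deprotonation, so the stereocenter is untouched.

**Step 3**
Reactants: 3 (2R)-2-(benzyloxy)-3-[4-(benzyloxy)phenyl]propanoic acid
Product: 4 (2R)-2-(benzyloxy)-3-[4-(benzyloxy)phenyl]propanoyl chloride
Conditions: (COCl)2 (1.5 equiv), DMF (cat.), CH2Cl2, 0 °C to rt; concentrate, use crude
Reagents that add atoms: oxalyl chloride (O=C(Cl)C(=O)Cl)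
Why: Standard acid chloride formation under Vilsmeier-type catalysis; α-alkoxy acid chlorides are configurationally stable in the absence of amine base.

**Step 4**
Reactants: 4 (2R)-2-(benzyloxy)-3-[4-(benzyloxy)phenyl]propanoyl chloride; 5 (E)-4-methoxybut-3-en-2-one
Product: 7 (1E,6R)-6-(benzyloxy)-7-[4-(benzyloxy)phenyl]-1-methoxyhept-1-ene-3,5-dione, via lithium dienolate 6 (not isolated)
Conditions: 5 (2.1 equiv), LiN(SiMe3)2 (2.1 equiv), THF, –78 °C; then 4, –78 °C; 1 M HCl quench
Reagents that add atoms: none
Why: Crossed Claisen C-acylation of the kinetic lithium enolate of the vinylogous ester by the acid chloride should give the β-diketone, the second equivalent of enolate deprotonating the product so that it is not acylated again; low temperature and the absence of amine base avoid ketene formation and loss of configuration at C7.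

**Step 5**
Reactants: 7 (1E,6R)-6-(benzyloxy)-7-[4-(benzyloxy)phenyl]-1-methoxyhept-1-ene-3,5-dione
Product: 8 2-{(1R)-1-(benzyloxy)-2-[4-(benzyloxy)phenyl]ethyl}-4H-pyran-4-one
Conditions: CF3CO2H (2 equiv), CH2Cl2, rt
Reagents that add atoms: none
Why: Acid-catalysed 6-endo oxa-Michael addition of the diketone enol oxygen to the β-methoxy enone followed by loss of methanol (addition–elimination) is the established route to 2-substituted γ-pyrones and is driven by formation of the aromatic pyranone; C7 is not enolized toward under these conditions.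

**Step 6**
Reactants: 8 2-{(1R)-1-(benzyloxy)-2-[4-(benzyloxy)phenyl]ethyl}-4H-pyran-4-one; 9 [4-(benzyloxy)-3-methoxyphenyl]boronic acid
Product: 10 (2R)-2-[4-(benzyloxy)-3-methoxyphenyl]-6-{(1R)-1-(benzyloxy)-2-[4-(benzyloxy)phenyl]ethyl}-2,3-dihydro-4H-pyran-4-one
Conditions: 9 (2 equiv), Pd(OCOCF3)2 (5 mol %), (S)-4-tert-butyl-2-(pyridin-2-yl)-4,5-dihydrooxazole (6 mol %), NH4PF6 (30 mol %), H2O (5 equiv), ClCH2CH2Cl, 60 °C, argon
Reagents that add atoms: none
Why: Proposed new method: transmetalation of 9 to the cationic pyridine–oxazoline complex of divalent palladium gives an aryl–palladium species that inserts the less substituted C5=C6 double bond of the pyranone (syn carbopalladation, aryl to the oxygen-bearing carbon C6), and the resulting palladium enolate is protonated by water, which releases 10 and the palladium hydroxide that re-enters transmetalation. The closest known reaction type is the asymmetric conjugate addition of arylboronic acids to chromones (benzo-fused 4-pyranones) and cyclic enones under the same Pd(OCOCF3)2/pyridine–oxazoline conditions; the extension is to a monocyclic 4H-pyran-4-one, whose modest aromatic stabilisation is given up. No ring is closed: the flat pyranone ring itself becomes the oxane ring of the target. The new stereocenter (the aryl-bearing carbon, 2R) is set by the tert-butyl group of the ligand, which differentiates the two faces of the coordinated C5=C6 bond, while the existing center C7 lies across the ring oxygen on a planar ring and should exert no meaningful bias. The step needs site selectivity for C6 over the substituted terminus C2 and arrest after one addition: C2 carries a branched alkyl group, so insertion there would have to build a fully substituted carbon, and 10 is a β-alkoxy-β-alkyl enone that is much less reactive than 8. Return to an arylated pyranone by β-hydride elimination is disfavoured because the C6 hydrogen is anti to palladium after syn insertion and because no oxidant is present.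

**Step 7**
Reactants: 10 (2R)-2-[4-(benzyloxy)-3-methoxyphenyl]-6-{(1R)-1-(benzyloxy)-2-[4-(benzyloxy)phenyl]ethyl}-2,3-dihydro-4H-pyran-4-one
Product: 11 (2R,6S)-2-(4-hydroxy-3-methoxyphenyl)-6-[(1R)-1-hydroxy-2-(4-hydroxyphenyl)ethyl]oxan-4-one
Conditions: H2 (1 atm), 10% Pd/C, EtOAc/EtOH, rt
Reagents that add atoms: none
Why: Heterogeneous hydrogenation should add hydrogen syn to the C5=C6 enol-ether bond from the face opposite the C2 aryl group, as with other 2,6-disubstituted dihydropyranones, which gives the 2,6-cis ring (6S); the same catalyst cleaves the three O-benzyl ethers by hydrogenolysis, while the ring C2–O bond of the saturated oxane is cleaved much more slowly.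

**Step 8**
Reactants: 11 (2R,6S)-2-(4-hydroxy-3-methoxyphenyl)-6-[(1R)-1-hydroxy-2-(4-hydroxyphenyl)ethyl]oxan-4-one
Product: 12 (2R,4R,6S)-2-(4-hydroxy-3-methoxyphenyl)-6-[(1R)-1-hydroxy-2-(4-hydroxyphenyl)ethyl]oxan-4-ol
Conditions: NaBH4, MeOH, 0 °C
Reagents that add atoms: none
Why: Borohydride reduction of the chair ketone, locked by its two equatorial substituents, should proceed by axial hydride attack and give the equatorial alcohol (4R), cis to both ring substituents; phenols and the side-chain alcohol are unaffected.

**Compound list**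

1 | O-benzyl-D-tyrosine, (2R)-2-amino-3-[4-(benzyloxy)phenyl]propanoic acid | N[C@H](Cc1ccc(OCc2ccccc2)cc1)C(=O)O | starting material
2 | (2R)-3-[4-(benzyloxy)phenyl]-2-hydroxypropanoic acid | O[C@H](Cc1ccc(OCc2ccccc2)cc1)C(=O)O | intermediate
3 | (2R)-2-(benzyloxy)-3-[4-(benzyloxy)phenyl]propanoic acid | O=C(O)[C@H](OCc1ccccc1)Cc1ccc(OCc2ccccc2)cc1 | intermediate
4 | (2R)-2-(benzyloxy)-3-[4-(benzyloxy)phenyl]propanoyl chloride | O=C(Cl)[C@H](OCc1ccccc1)Cc1ccc(OCc2ccccc2)cc1 | intermediate
5 | (E)-4-methoxybut-3-en-2-one | CC(=O)/C=C/OC | starting material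
6 | lithium (3E)-4-methoxybuta-1,3-dien-2-olate | [Li+].[O-]C(=C)/C=C/OC | intermediate
7 | (1E,6R)-6-(benzyloxy)-7-[4-(benzyloxy)phenyl]-1-methoxyhept-1-ene-3,5-dione | CO/C=C/C(=O)CC(=O)[C@H](OCc1ccccc1)Cc1ccc(OCc2ccccc2)cc1 | intermediate
8 | 2-{(1R)-1-(benzyloxy)-2-[4-(benzyloxy)phenyl]ethyl}-4H-pyran-4-one | O=c1cc([C@H](OCc2ccccc2)Cc2ccc(OCc3ccccc3)cc2)occ1 | intermediate
9 | [4-(benzyloxy)-3-methoxyphenyl]boronic acid | COc1cc(B(O)O)ccc1OCc1ccccc1 | starting material
10 | (2R)-2-[4-(benzyloxy)-3-methoxyphenyl]-6-{(1R)-1-(benzyloxy)-2-[4-(benzyloxy)phenyl]ethyl}-2,3-dihydro-4H-pyran-4-one | COc1cc([C@H]2CC(=O)C=C([C@H](OCc3ccccc3)Cc3ccc(OCc4ccccc4)cc3)O2)ccc1OCc1ccccc1 | intermediate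
11 | (2R,6S)-2-(4-hydroxy-3-methoxyphenyl)-6-[(1R)-1-hydroxy-2-(4-hydroxyphenyl)ethyl]oxan-4-one | COc1cc([C@H]2CC(=O)C[C@@H]([C@H](O)Cc3ccc(O)cc3)O2)ccc1O | intermediate
12 | (2R,4R,6S)-2-(4-hydroxy-3-methoxyphenyl)-6-[(1R)-1-hydroxy-2-(4-hydroxyphenyl)ethyl]oxan-4-ol | COc1cc([C@H]2C[C@@H](O)C[C@@H]([C@H](O)Cc3ccc(O)cc3)O2)ccc1O | target

**Totals**

Total step count: 8. Longest linear sequence: 8 steps (1 to 12); 5 and 9 enter as purchased compounds.

**Steps most likely to fail**

1. Step 6 (proposed new method). The monocyclic pyranone may be too unreactive (its basic carbonyl can bind the cationic palladium, and aromatic stabilisation must be given up). The palladium enolate may rearomatize by β-hydride elimination, or enantiofacial control may be poor.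
Fallback, from 8 back to 10: silylation of the pyranone carbonyl with t-BuMe2SiOTf in CH2Cl2 should give the 2-{(1R)-1-(benzyloxy)-2-[4-(benzyloxy)phenyl]ethyl}-4-[(tert-butyldimethylsilyl)oxy]pyrylium trifluoromethanesulfonate F1. At –78 °C this is treated with [4-(benzyloxy)-3-methoxyphenyl]magnesium bromide F2 (from 1-(benzyloxy)-4-bromo-2-methoxybenzene and Mg in THF) and CuBr·SMe2 (cat.). Addition at the unsubstituted α-carbon, a known reaction type for 4-silyloxypyrylium and benzopyrylium salts, should give the 2-aryl-4-silyloxy-2H-pyran F3 as both epimers at the new center. Mild acid hydrolysis of the silyl enol ether gives 10 together with its (2S)-epimer F4, and the two diastereomers are separated by chromatography. Stereocontrol at this center is replaced by separation.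

2. Step 7. Facial selectivity of hydrogen delivery may be poor, because the C7 center next to the alkene competes with the remote aryl group. Hydrogenolysis of the allylic C7–O bond, or of the ring benzylic C–O bond while it is still part of the vinylogous ester, may also precede saturation of the alkene.
Fallback, from 10 back to 12: conjugate reduction with LiBH(s-Bu)3 in THF at –78 °C should deliver hydride axially to C6 and give, after protonation of the enolate, the 2,6-cis (2R,6S)-2-[4-(benzyloxy)-3-methoxyphenyl]-6-{(1R)-1-(benzyloxy)-2-[4-(benzyloxy)phenyl]ethyl}oxan-4-one F5. NaBH4 in MeOH then gives the equatorial alcohol, (2R,4R,6S)-2-[4-(benzyloxy)-3-methoxyphenyl]-6-{(1R)-1-(benzyloxy)-2-[4-(benzyloxy)phenyl]ethyl}oxan-4-ol F6. Hydrogenolysis of the three benzyl ethers (H2, Pd(OH)2/C, EtOAc) on this saturated oxane, which no longer holds an allylic or vinylogous-ester C–O bond, gives 12.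

3. Step 4. The dienolate may be acylated on oxygen instead of carbon, the product may be acylated twice, or the acid chloride may lose configuration through ketene formation.
Fallback, from 3 back to 7: reduction of the acid with BH3·THF should give (2R)-2-(benzyloxy)-3-[4-(benzyloxy)phenyl]propan-1-ol F7. Dess–Martin oxidation gives (2R)-2-(benzyloxy)-3-[4-(benzyloxy)phenyl]propanal F8, which is used at once. Aldol addition of lithium dienolate 6 at –78 °C gives (1E,6R)-6-(benzyloxy)-7-[4-(benzyloxy)phenyl]-5-hydroxy-1-methoxyhept-1-en-3-one F9 as a mixture of carbinol epimers, which does not matter. A second Dess–Martin oxidation converts the β-hydroxy ketone into diketone 7.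

**Further compounds**

F1 | step 6 | 2-{(1R)-1-(benzyloxy)-2-[4-(benzyloxy)phenyl]ethyl}-4-[(tert-butyldimethylsilyl)oxy]pyrylium trifluoromethanesulfonate | CC(C)(C)[Si](C)(C)Oc1cc([C@H](OCc2ccccc2)Cc2ccc(OCc3ccccc3)cc2)[o+]cc1.[O-]S(=O)(=O)C(F)(F)F
F2 | step 6 | [4-(benzyloxy)-3-methoxyphenyl]magnesium bromide | COc1cc([Mg]Br)ccc1OCc1ccccc1
F3 | step 6 | {[2-[4-(benzyloxy)-3-methoxyphenyl]-6-{(1R)-1-(benzyloxy)-2-[4-(benzyloxy)phenyl]ethyl}-2H-pyran-4-yl]oxy}(tert-butyl)dimethylsilane, both epimers at ring C2 | COc1cc(C2C=C(O[Si](C)(C)C(C)(C)C)C=C([C@H](OCc3ccccc3)Cc3ccc(OCc4ccccc4)cc3)O2)ccc1OCc1ccccc1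
F4 | step 6 | (2S)-2-[4-(benzyloxy)-3-methoxyphenyl]-6-{(1R)-1-(benzyloxy)-2-[4-(benzyloxy)phenyl]ethyl}-2,3-dihydro-4H-pyran-4-one | COc1cc([C@@H]2CC(=O)C=C([C@H](OCc3ccccc3)Cc3ccc(OCc4ccccc4)cc3)O2)ccc1OCc1ccccc1
F5 | step 7 | (2R,6S)-2-[4-(benzyloxy)-3-methoxyphenyl]-6-{(1R)-1-(benzyloxy)-2-[4-(benzyloxy)phenyl]ethyl}oxan-4-one | COc1cc([C@H]2CC(=O)C[C@@H]([C@H](OCc3ccccc3)Cc3ccc(OCc4ccccc4)cc3)O2)ccc1OCc1ccccc1
F6 | step 7 | (2R,4R,6S)-2-[4-(benzyloxy)-3-methoxyphenyl]-6-{(1R)-1-(benzyloxy)-2-[4-(benzyloxy)phenyl]ethyl}oxan-4-ol | COc1cc([C@H]2C[C@@H](O)C[C@@H]([C@H](OCc3ccccc3)Cc3ccc(OCc4ccccc4)cc3)O2)ccc1OCc1ccccc1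
F7 | step 4 | (2R)-2-(benzyloxy)-3-[4-(benzyloxy)phenyl]propan-1-ol | OC[C@H](OCc1ccccc1)Cc1ccc(OCc2ccccc2)cc1
F8 | step 4 | (2R)-2-(benzyloxy)-3-[4-(benzyloxy)phenyl]propanal | O=C[C@H](OCc1ccccc1)Cc1ccc(OCc2ccccc2)cc1
F9 | step 4 | (1E,6R)-6-(benzyloxy)-7-[4-(benzyloxy)phenyl]-5-hydroxy-1-methoxyhept-1-en-3-one, both C5 epimers | CO/C=C/C(=O)CC(O)[C@H](OCc1ccccc1)Cc1ccc(OCc2ccccc2)cc1
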